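**Strategy.** Ring B of the 1,2-dihydronaphthalene is cut into two three-carbon pieces: the benzhydryl unit C1–C8a–C4a of ring A and the itaconate unit C2–C3–C4. The key step is a palladium-catalysed asymmetric [3+3] annulation. A racemic ortho-bromobenzhydryl carbonate and dimethyl itaconate give, in one flask, the C1–C2 bond by enantioselective benzylic alkylation and the C4–C4a bond by Heck closure, with C3=C4 in place. It exploits that C1 is doubly benzylic and ionisable while C4a is the ring A carbon ortho to it, matching the nucleophilic C2 and the Heck-active C4 of itaconate. Ester reduction ends the route.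

Key step: step 2

Remark on numbering: atom numbers are those of the 1,2-dihydronaphthalene of the target; ring A is the trimethoxybenzo ring (C4a to C8a), ring B the dihydro ring (C1 to C4), ring C the 3,4-dimethoxyphenyl group on C1.

Assumption: (R)-H8-BINAP is taken as the ligand antipode that leads to the (1R) series; if the sense of induction proves opposite, the (S)-ligand is used and nothing else changes.

**Step 1**
Reactants: 1 5-bromo-1,2,3-trimethoxybenzene; 2 3,4-dimethoxybenzaldehyde
Product: 5 tert-butyl (6-bromo-2,3,4-trimethoxyphenyl)(3,4-dimethoxyphenyl)methyl carbonate (racemic), via aryllithium 3 (not isolated), via lithium alkoxide 4 (not isolated)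
Conditions: lithium 2,2,6,6-tetramethylpiperidide (from n-BuLi and 2,2,6,6-tetramethylpiperidine), THF, −78 °C; then 2, −78 °C; then Boc2O, −78 °C to 0 °C
Reagents that add atoms: di-tert-butyl dicarbonate (Boc2O), CC(C)(C)OC(=O)OC(=O)OC(C)(C)C
Why: Directed ortho-lithiation at the only kind of ring C–H in 1 (flanked by Br and OMe), 1,2-addition of the aryllithium to the aldehyde and O-acylation of the lithium alkoxide are routine operations, and the new benzhydryl centre is left racemic on purpose because it is ionised in step 2.

**Step 2**
Reactants: 5 tert-butyl (6-bromo-2,3,4-trimethoxyphenyl)(3,4-dimethoxyphenyl)methyl carbonate (racemic); 6 dimethyl itaconate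
Product: 8 dimethyl (1R,2S)-1-(3,4-dimethoxyphenyl)-6,7,8-trimethoxy-1,2-dihydronaphthalene-2,3-dicarboxylate, via benzylic alkylation product 7 (not isolated)
Conditions: 6 (1.5 equiv), [Pd(η3-C3H5)Cl]2 (2.5 mol %), (R)-H8-BINAP (6 mol %), Cs2CO3 (2.2 equiv), 1,4-dioxane, 60 °C, then 100 °C
Reagents that add atoms: none
Why: Proposed new method: zerovalent palladium bearing (R)-H8-BINAP ionises the benzhydryl carbonate of 5 at 60 °C to a pair of rapidly interconverting η3-diarylmethyl complexes, the tert-butoxide released deprotonates 6, and outer-sphere α-attack of the itaconate dienolate forms C1–C2 and gives 7; at 100 °C the same catalyst inserts into the C–Br bond, and Mizoroki–Heck carbopalladation onto the acrylate CH2 followed by syn β-hydride elimination of the benzylic hydrogen forms C4–C4a and the C3=C4 double bond. The closest known reaction types are the palladium-catalysed asymmetric benzylic alkylation of stabilised carbanions with racemic diarylmethyl carbonates (a dynamic kinetic asymmetric transformation) and the intramolecular Heck reaction of α-substituted acrylates; their merger in one flask on an itaconate is new. Ring B closes in the Heck stage in the 6-endo-trig mode. C1 is set by the chiral ligand, which selects one of the equilibrating η3-benzyl diastereomers for attack, and C2 is set by the substrate: its α-ester, allylic hydrogen equilibrates through the dienolate under Cs2CO3 and should settle trans to the C1 aryl group, where both substituents are pseudoaxial and avoid the C8 methoxy group and the C3 ester. The step needs α- over γ-alkylation of the dienolate, which the higher charge density at the ester-bearing carbon should secure, and 6-endo over 5-exo closure, which the polarised acrylate (aryl to the unsubstituted β-carbon) and the crowding of a quaternary C3 flanked by two tertiary centres should secure. The order of the two events is fixed by the temperature programme, since the electron-rich aryl bromide is not expected to add to the bisphosphine complex at 60 °C.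

**Step 3**
Reactants: 8 dimethyl (1R,2S)-1-(3,4-dimethoxyphenyl)-6,7,8-trimethoxy-1,2-dihydronaphthalene-2,3-dicarboxylate
Product: 9 [(1R,2S)-1-(3,4-dimethoxyphenyl)-6,7,8-trimethoxy-1,2-dihydronaphthalene-2,3-diyl]dimethanol (CNP0274357.1)
Conditions: i-Bu2AlH (6 equiv), CH2Cl2, −78 °C to 0 °C; aqueous potassium sodium tartrate work-up
Reagents that add atoms: none
Why: Hydride reduction of both esters with i-Bu2AlH should give 1,2-reduction of the aryl-conjugated ester without touching C3=C4 and, being non-basic, should leave C1 and C2 untouched; no new stereocentre is formed.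

**Compound list**
1 | 5-bromo-1,2,3-trimethoxybenzene | COc1cc(Br)cc(OC)c1OC | starting material
2 | 3,4-dimethoxybenzaldehyde | COc1ccc(C=O)cc1OC | starting material
3 | (6-bromo-2,3,4-trimethoxyphenyl)lithium | [Li]c1c(Br)cc(OC)c(OC)c1OC | intermediate
4 | lithium (6-bromo-2,3,4-trimethoxyphenyl)(3,4-dimethoxyphenyl)methanolate (racemic) | [Li]OC(c1ccc(OC)c(OC)c1)c1c(Br)cc(OC)c(OC)c1OC | intermediate
5 | tert-butyl (6-bromo-2,3,4-trimethoxyphenyl)(3,4-dimethoxyphenyl)methyl carbonate (racemic) | COc1ccc(C(OC(=O)OC(C)(C)C)c2c(Br)cc(OC)c(OC)c2OC)cc1OC | intermediate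
6 | dimethyl itaconate (dimethyl 2-methylidenebutanedioate) | C=C(CC(=O)OC)C(=O)OC | starting material
7 | dimethyl 2-[(R)-(6-bromo-2,3,4-trimethoxyphenyl)(3,4-dimethoxyphenyl)methyl]-3-methylidenebutanedioate (both C2 epimers, interconverting) | COc1ccc([C@H](c2c(Br)cc(OC)c(OC)c2OC)C(C(=O)OC)C(=C)C(=O)OC)cc1OC | intermediate
8 | dimethyl (1R,2S)-1-(3,4-dimethoxyphenyl)-6,7,8-trimethoxy-1,2-dihydronaphthalene-2,3-dicarboxylate | COc1ccc([C@@H]2c3c(cc(OC)c(OC)c3OC)C=C(C(=O)OC)[C@H]2C(=O)OC)cc1OC | intermediate
9 | [(1R,2S)-1-(3,4-dimethoxyphenyl)-6,7,8-trimethoxy-1,2-dihydronaphthalene-2,3-diyl]dimethanol | COc1ccc([C@@H]2c3c(cc(OC)c(OC)c3OC)C=C(CO)[C@H]2CO)cc1OC | target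

Total step count: 3. Longest linear sequence: 3 steps (1 → 5 → 8 → 9).

**Steps most likely to fail**

1. Step 2 (Proposed new method). The risks are:
   - ionisation of the very electron-rich carbonate without palladium, which would give racemic alkylation;
   - weak discrimination between the two η3-benzyl diastereomers;
   - γ-alkylation or self-addition of the itaconate dienolate;
   - 5-exo instead of 6-endo carbopalladation;
   - base-mediated migration of the C3=C4 double bond out of conjugation with ring A, which would also put C1 at risk.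

   Fallback (known chemistry; sets out from 5 and comes back at 8): itaconic anhydride is opened at its non-conjugated carbonyl by the lithium salt of (S)-4-benzyl-1,3-oxazolidin-2-one (THF, −78 °C) to give 4-[(4S)-4-benzyl-2-oxo-1,3-oxazolidin-3-yl]-2-methylidene-4-oxobutanoic acid F1. Me3SiCHN2 in toluene/MeOH converts it into the methyl ester F2. A Mizoroki–Heck reaction of 5 with F2 under ligand-free phase-transfer conditions (Pd(OAc)2, n-Bu4NCl, NaHCO3, DMF, 80 °C), where the benzylic carbonate is not expected to ionise, should give the (E)-arylidene imide F3. TiCl4 and i-Pr2NEt in CH2Cl2 (−78 to −20 °C) then form the chelated chlorotitanium (Z)-enolate and ionise the carbonate. The intramolecular SN1 alkylation should close ring B on the enolate face opposite the benzyl group of the auxiliary (2S), with the C1 aryl group trans, to give the imide F4. MeOMgBr in MeOH/CH2Cl2 at 0 °C exchanges the auxiliary for OMe and returns 8.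

2. Step 1. The risks are loss of LiBr from the ortho-bromoaryllithium to an aryne before the aldehyde arrives, and incomplete deprotonation of the electron-rich ring.

   Fallback (sets out from 1 and comes back at 5): Friedel–Crafts acylation of 1 with 3,4-dimethoxybenzoyl chloride (SnCl4, CH2Cl2, 0 °C) can only occur at the two equivalent free positions and should give (6-bromo-2,3,4-trimethoxyphenyl)(3,4-dimethoxyphenyl)methanone F5. NaBH4 in MeOH/THF reduces it to the racemic alcohol (6-bromo-2,3,4-trimethoxyphenyl)(3,4-dimethoxyphenyl)methanol F6. Boc2O with catalytic 4-(dimethylamino)pyridine and Et3N in CH2Cl2 then gives 5.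

3. Step 3. The risks are conjugate hydride delivery or hydroalumination at the styrenyl double bond once the allylic alkoxide has formed, and stalling at a lactol or lactone because the C2 ester is hindered.

   Fallback (sets out from 8 and comes back at 9): saponification with LiOH in THF/H2O at room temperature should give (1R,2S)-1-(3,4-dimethoxyphenyl)-6,7,8-trimethoxy-1,2-dihydronaphthalene-2,3-dicarboxylic acid F7. BH3·THF at 0 °C reduces the two carboxylic acids faster than it adds to the trisubstituted aryl-conjugated alkene and should give 9.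

**Further compounds**
F1 | step 2 | 4-[(4S)-4-benzyl-2-oxo-1,3-oxazolidin-3-yl]-2-methylidene-4-oxobutanoic acid | OC(=O)C(=C)CC(=O)N1C(=O)OC[C@@H]1Cc1ccccc1
F2 | step 2 | methyl 4-[(4S)-4-benzyl-2-oxo-1,3-oxazolidin-3-yl]-2-methylidene-4-oxobutanoate | COC(=O)C(=C)CC(=O)N1C(=O)OC[C@@H]1Cc1ccccc1
F3 | step 2 | methyl (E)-4-[(4S)-4-benzyl-2-oxo-1,3-oxazolidin-3-yl]-2-{[2-{[(tert-butoxycarbonyl)oxy](3,4-dimethoxyphenyl)methyl}-3,4,5-trimethoxyphenyl]methylidene}-4-oxobutanoate (both epimers at the benzhydryl carbon) | COC(=O)C(/CC(=O)N1C(=O)OC[C@@H]1Cc1ccccc1)=C/c1cc(OC)c(OC)c(OC)c1C(OC(=O)OC(C)(C)C)c1ccc(OC)c(OC)c1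
F4 | step 2 | methyl (1R,2S)-2-{[(4S)-4-benzyl-2-oxo-1,3-oxazolidin-3-yl]carbonyl}-1-(3,4-dimethoxyphenyl)-6,7,8-trimethoxy-1,2-dihydronaphthalene-3-carboxylate | COc1ccc([C@@H]2c3c(cc(OC)c(OC)c3OC)C=C(C(=O)OC)[C@H]2C(=O)N4C(=O)OC[C@@H]4Cc5ccccc5)cc1OC
F5 | step 1 | (6-bromo-2,3,4-trimethoxyphenyl)(3,4-dimethoxyphenyl)methanone | COc1ccc(C(=O)c2c(Br)cc(OC)c(OC)c2OC)cc1OC
F6 | step 1 | (6-bromo-2,3,4-trimethoxyphenyl)(3,4-dimethoxyphenyl)methanol (racemic) | COc1ccc(C(O)c2c(Br)cc(OC)c(OC)c2OC)cc1OC
F7 | step 3 | (1R,2S)-1-(3,4-dimethoxyphenyl)-6,7,8-trimethoxy-1,2-dihydronaphthalene-2,3-dicarboxylic acid | COc1ccc([C@@H]2c3c(cc(OC)c(OC)c3OC)C=C(C(=O)O)[C@H]2C(=O)O)cc1OC
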